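Everything rests on the C4–C4a bond of ring C. Ring A is introduced as 3-methoxy-5-(methoxymethoxy)benzyne (triple bond C4a≡C8a) and ring B as a 2-arylacrylic acid. In one operation the carboxylate oxygen adds to C8a, the C4a carbanion closes on the acyl carbon C4, and the freed phenolate O1 closes ring C on the acrylate terminus C2, giving the isoflavanone. The step exploits the contiguous C5(OMe)–C4a(C)–C8a(O) array of ring A: the C5 methoxy group beside the triple bond fixes the orientation. The precursors are a silylaryl triflate from 5-bromovanillin and an acid from two directed lithiations. Transfer hydrogenation with dynamic kinetic resolution then sets (3R), and C4 is deoxygenated.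

Key step: step 9

Remark: isoflavan numbering is used throughout (O1, C2, C3, C4, C4a, C5 to C8, C8a for rings C and A, primed numbers for ring B). The stereocentre in the target SMILES is read as (3R).

Step 1
Reactants: 1 5-bromovanillin (3-bromo-4-hydroxy-5-methoxybenzaldehyde)
Product: 2 2-bromo-6-methoxybenzene-1,4-diol
Conditions: H2O2 (30% aq), NaOH (aq), N2, 0 °C to rt; then HCl (2 M)
Reagents that add atoms: hydrogen peroxide, OO
Why: Dakin oxidation, in which the para-hydroxy group drives aryl migration in the peroxide adduct of the aldehyde and hydrolysis of the aryl formate places the future C7 oxygen para to the future C4a oxygen.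

Step 2
Reactants: 2 2-bromo-6-methoxybenzene-1,4-diol
Product: 3 1-bromo-3-methoxy-2,5-bis(trimethylsilyloxy)benzene
Conditions: HN(SiMe3)2, THF, 70 °C; concentrate
Reagents that add atoms: hexamethyldisilazane, C[Si](C)(C)N[Si](C)(C)C
Why: O-silylation of both phenols with hexamethyldisilazane, which releases only ammonia, puts a silyl group on the oxygen next to bromine for the shift in step 3.

Step 3
Reactants: 3 1-bromo-3-methoxy-2,5-bis(trimethylsilyloxy)benzene
Product: 6 4-hydroxy-2-methoxy-6-(trimethylsilyl)phenyl triflate, via lithium phenolate 4 (not isolated), via silyl ether triflate 5 (not isolated)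
Conditions: n-BuLi, THF, −78 °C; Tf2O, −78 °C to 0 °C; then citric acid (cat.), MeOH, rt
Reagents that add atoms: triflic anhydride, O=S(=O)(OS(=O)(=O)C(F)(F)F)C(F)(F)F
Why: Bromine–lithium exchange and 1,3-retro-Brook O-to-C silyl migration move the flanking silyl group to C8a, phenolate 4 is triflated at the C4a oxygen, and mild methanolysis removes only the remaining O-silyl group because the C-silyl carbon is meta to both oxygen donors.

Step 4
Reactants: 6 4-hydroxy-2-methoxy-6-(trimethylsilyl)phenyl triflate
Product: 7 2-methoxy-4-(methoxymethoxy)-6-(trimethylsilyl)phenyl triflate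
Conditions: MOMCl, i-Pr2NEt, CH2Cl2, 0 °C to rt
Reagents that add atoms: chloromethyl methyl ether, COCCl
Why: MOM protection (O-alkylation of the only free phenol) caps the C7 oxygen with a group that is stable to fluoride and cannot add to the aryne.

Step 5
Reactants: 8 3-methoxyphenol
Product: 9 1-methoxy-3-(methoxymethoxy)benzene
Conditions: MOMCl, i-Pr2NEt, CH2Cl2, 0 °C to rt
Reagents that add atoms: chloromethyl methyl ether, COCCl
Why: MOM protection of the phenol also installs the directing group for both lithiations.

Step 6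
Reactants: 9 1-methoxy-3-(methoxymethoxy)benzene
Product: 11 1-methoxy-3-(methoxymethoxy)-2-(3-methylbut-2-enyl)benzene, via 2-lithioarene 10 (not isolated)
Conditions: n-BuLi, THF, 0 °C to rt; prenyl bromide, −78 °C to rt
Reagents that add atoms: prenyl bromide, CC(C)=CCBr
Why: Directed ortho-metalation takes place at the carbon flanked by both oxygen substituents, and aryllithium 10 is alkylated by SN2 attack at the primary carbon of the allylic bromide.

Step 7
Reactants: 11 1-methoxy-3-(methoxymethoxy)-2-(3-methylbut-2-enyl)benzene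
Product: 14 methyl 2-[4-methoxy-2-(methoxymethoxy)-3-(3-methylbut-2-enyl)phenyl]acrylate, via aryllithium 12 (not isolated), via arylzinc chloride 13 (not isolated)
Conditions: s-BuLi, TMEDA, THF, −78 °C; ZnCl2, −78 °C to rt; methyl 2-bromoacrylate, Pd(PPh3)4 (5 mol%), THF, 50 °C
Reagents that add atoms: methyl 2-bromoacrylate, COC(=O)C(Br)=C
Why: A second, kinetically controlled directed ortho-metalation occurs at the free position next to the stronger director OMOM, and transmetalation to zinc allows Negishi coupling with the alpha-bromoacrylate under zerovalent palladium catalysis.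

Step 8
Reactants: 14 methyl 2-[4-methoxy-2-(methoxymethoxy)-3-(3-methylbut-2-enyl)phenyl]acrylate
Product: 15 2-[4-methoxy-2-(methoxymethoxy)-3-(3-methylbut-2-enyl)phenyl]acrylic acid
Conditions: LiOH, THF/H2O, rt; then HCl (1 M) to pH 4, 0 °C
Reagents that add atoms: lithium hydroxide, [Li+].[OH-]
Why: Saponification of the methyl ester followed by cold, weakly acidic work-up should leave the MOM ether and the prenyl group untouched.

Step 9
Reactants: 7 2-methoxy-4-(methoxymethoxy)-6-(trimethylsilyl)phenyl triflate; 15 2-[4-methoxy-2-(methoxymethoxy)-3-(3-methylbut-2-enyl)phenyl]acrylic acid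
Product: 19 rac-5-methoxy-7-(methoxymethoxy)-3-[4-methoxy-2-(methoxymethoxy)-3-(3-methylbut-2-enyl)phenyl]chroman-4-one, via 3-methoxy-5-(methoxymethoxy)benzyne 16 (not isolated), via cesium benzoxetolate 17 (not isolated), via vinyl ketone phenolate 18 (not isolated)
Conditions: CsF, 15 (1.2 equiv), THF, 125 °C, sealed tube
Reagents that add atoms: none
Why: Fluoride-induced 1,2-elimination of 7 releases aryne 16, whose C4a≡C8a triple bond is polarised by the inductively withdrawing C5 methoxy group beside C4a, so the carboxylate oxygen of 15 adds at the distal carbon C8a and the carbanion develops at C4a. This carbanion closes on the neighbouring acyl carbon (4-exo-trig), which forms the C4–C4a bond and gives benzoxetolate 17; cleavage of its C4–O1 bond gives ketone phenolate 18, and O1 then adds to the methylene terminus C2 (6-endo-trig oxa-Michael addition) to complete ring C. The closest known reaction type is the formal insertion of arynes into the C–O bond of carboxylic acids, which converts alpha,beta-unsaturated acids into chroman-4-ones. The new stereocentre C3 arises by uncontrolled protonation of the enolate, so 19 is racemic and configurationally labile, a property that step 10 uses. The step needs regioselectivity (secured by the C5 methoxy group, which outweighs the remote C7 substituent), acyl transfer instead of protonation of the C4a carbanion (favoured by THF at high temperature), and 1,2- instead of 1,4-attack on the acrylate (favoured by the Z conformation of the aryl ester, which holds C4a next to the carbonyl carbon). The slight excess of 15 should limit arylation of the product enolate and ene reaction of 16 at the prenyl group.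

Step 10
Reactants: 19 rac-5-methoxy-7-(methoxymethoxy)-3-[4-methoxy-2-(methoxymethoxy)-3-(3-methylbut-2-enyl)phenyl]chroman-4-one
Product: 20 (3R,4R)-5-methoxy-7-(methoxymethoxy)-3-[4-methoxy-2-(methoxymethoxy)-3-(3-methylbut-2-enyl)phenyl]chroman-4-ol (cis)
Conditions: RuCl[(R,R)-TsDPEN](p-cymene) (2 mol%), HCO2H/Et3N (5:2), EtOAc, 40 °C
Reagents that add atoms: none
Why: Noyori asymmetric transfer hydrogenation under dynamic kinetic resolution, in which Et3N racemises C3 through the enol, the (R,R)-catalyst delivers hydride to the ketone face that gives the (4R)-alcohol and consumes the (3R)-ketone because hydride then arrives anti to the C3 aryl group, should give the cis-(3R,4R)-alcohol and leave the prenyl alkene untouched.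

Step 11
Reactants: 20 (3R,4R)-5-methoxy-7-(methoxymethoxy)-3-[4-methoxy-2-(methoxymethoxy)-3-(3-methylbut-2-enyl)phenyl]chroman-4-ol
Product: 21 (3R)-5-methoxy-7-(methoxymethoxy)-3-[4-methoxy-2-(methoxymethoxy)-3-(3-methylbut-2-enyl)phenyl]chroman
Conditions: Et3SiH (3 equiv), CF3CO2H (2 equiv), CH2Cl2, −40 °C
Reagents that add atoms: none
Why: Ionic hydrogenation, in which the benzylic alcohol on the trioxygenated ring A ionises under cold mild acid and silane hydride traps the C4 cation, removes the C4 oxygen without touching C3, and both MOM groups and the prenyl group should survive the short cold exposure.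

Step 12
Reactants: 21 (3R)-5-methoxy-7-(methoxymethoxy)-3-[4-methoxy-2-(methoxymethoxy)-3-(3-methylbut-2-enyl)phenyl]chroman
Product: 22 (3R)-3-[2-hydroxy-4-methoxy-3-(3-methylbut-2-enyl)phenyl]-5-methoxychroman-7-ol (target)
Conditions: HCl (2 M aq), MeOH, 45 °C
Reagents that add atoms: none
Why: Acid-catalysed acetal exchange with methanol removes both MOM groups in one operation, and dilute acid with a short reaction time should avoid addition of the freed 2'-phenol to the prenyl alkene.

Compound list
1 | 5-bromovanillin (3-bromo-4-hydroxy-5-methoxybenzaldehyde) | COc1cc(C=O)cc(Br)c1O | starting material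
2 | 2-bromo-6-methoxybenzene-1,4-diol | COc1cc(O)cc(Br)c1O | intermediate
3 | 1-bromo-3-methoxy-2,5-bis(trimethylsilyloxy)benzene | COc1cc(O[Si](C)(C)C)cc(Br)c1O[Si](C)(C)C | intermediate
4 | lithium 2-methoxy-6-(trimethylsilyl)-4-(trimethylsilyloxy)phenolate | [Li+].COc1cc(O[Si](C)(C)C)cc([Si](C)(C)C)c1[O-] | intermediate
5 | 2-methoxy-6-(trimethylsilyl)-4-(trimethylsilyloxy)phenyl triflate | COc1cc(O[Si](C)(C)C)cc([Si](C)(C)C)c1OS(=O)(=O)C(F)(F)F | intermediate
6 | 4-hydroxy-2-methoxy-6-(trimethylsilyl)phenyl triflate | COc1cc(O)cc([Si](C)(C)C)c1OS(=O)(=O)C(F)(F)F | intermediate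
7 | 2-methoxy-4-(methoxymethoxy)-6-(trimethylsilyl)phenyl triflate | COCOc1cc(OC)c(OS(=O)(=O)C(F)(F)F)c([Si](C)(C)C)c1 | intermediate
8 | 3-methoxyphenol | COc1cccc(O)c1 | starting material
9 | 1-methoxy-3-(methoxymethoxy)benzene | COCOc1cccc(OC)c1 | intermediate
10 | [2-methoxy-6-(methoxymethoxy)phenyl]lithium | [Li]c1c(OC)cccc1OCOC | intermediate
11 | 1-methoxy-3-(methoxymethoxy)-2-(3-methylbut-2-enyl)benzene | COCOc1cccc(OC)c1CC=C(C)C | intermediate
12 | [4-methoxy-2-(methoxymethoxy)-3-(3-methylbut-2-enyl)phenyl]lithium | [Li]c1ccc(OC)c(CC=C(C)C)c1OCOC | intermediate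
13 | [4-methoxy-2-(methoxymethoxy)-3-(3-methylbut-2-enyl)phenyl]zinc chloride | Cl[Zn]c1ccc(OC)c(CC=C(C)C)c1OCOC | intermediate
14 | methyl 2-[4-methoxy-2-(methoxymethoxy)-3-(3-methylbut-2-enyl)phenyl]acrylate | COC(=O)C(=C)c1ccc(OC)c(CC=C(C)C)c1OCOC | intermediate
15 | 2-[4-methoxy-2-(methoxymethoxy)-3-(3-methylbut-2-enyl)phenyl]acrylic acid | OC(=O)C(=C)c1ccc(OC)c(CC=C(C)C)c1OCOC | intermediate
16 | 3-methoxy-5-(methoxymethoxy)benzyne | COCOC1=CC#CC(OC)=C1 | intermediate
17 | cesium 2-(1-arylvinyl)-2H-benzoxet-2-olate (four-membered ring C4a–C8a–O1–C4) | [Cs+].COCOc1cc(OC)c2c(c1)OC2([O-])C(=C)c1ccc(OC)c(CC=C(C)C)c1OCOC | intermediate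
18 | cesium phenolate of 1-[2-hydroxy-6-methoxy-4-(methoxymethoxy)phenyl]-2-arylprop-2-en-1-one | [Cs+].COCOc1cc([O-])c(C(=O)C(=C)c2ccc(OC)c(CC=C(C)C)c2OCOC)c(OC)c1 | intermediate
19 | rac-5-methoxy-7-(methoxymethoxy)-3-[4-methoxy-2-(methoxymethoxy)-3-(3-methylbut-2-enyl)phenyl]chroman-4-one | COc1cc(OCOC)cc2c1C(=O)C(c1ccc(OC)c(CC=C(C)C)c1OCOC)CO2 | intermediate
20 | (3R,4R)-cis-5-methoxy-7-(methoxymethoxy)-3-[4-methoxy-2-(methoxymethoxy)-3-(3-methylbut-2-enyl)phenyl]chroman-4-ol | COc1cc(OCOC)cc2c1[C@H](O)[C@H](c1ccc(OC)c(CC=C(C)C)c1OCOC)CO2 | intermediate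
21 | (3R)-5-methoxy-7-(methoxymethoxy)-3-[4-methoxy-2-(methoxymethoxy)-3-(3-methylbut-2-enyl)phenyl]chroman | COc1cc(OCOC)cc2c1C[C@H](c1ccc(OC)c(CC=C(C)C)c1OCOC)CO2 | intermediate
22 | (3R)-3-[2-hydroxy-4-methoxy-3-(3-methylbut-2-enyl)phenyl]-5-methoxychroman-7-ol | COc1cc(O)cc2c1C[C@H](c1ccc(OC)c(CC=C(C)C)c1O)CO2 | target

Total step count: 12. Longest linear sequence: 8 (steps 1–4 or steps 5–8, then steps 9–12).

Steps most likely to fail

1. Step 9. Three processes may compete with acyl transfer:
- polymerisation of the acrylic acid at 125 °C,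
- conjugate attack of the C4a carbanion on the unsubstituted acrylate terminus,
- protonation of that carbanion before it reaches the acyl carbon.

The fallback removes the acrylate from the aryne step and adds C2 afterwards. It sets out from 11. Aryllithium 12, made as in step 7, opens ethylene oxide to give 2-[4-methoxy-2-(methoxymethoxy)-3-(3-methylbut-2-enyl)phenyl]ethanol F1. TEMPO/PhI(OAc)2 in MeCN/H2O oxidises it to the arylacetic acid F2. The same aryne insertion with 7 and CsF, through 16, gives the 2-hydroxydeoxybenzoin F3, again by closure of the C4a carbanion on the acyl carbon. Paraformaldehyde and Et2NH in EtOH at reflux (Mannich methylenation, then oxa-Michael closure through 18) bring the route back to 19.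

2. Step 11. The C3 configuration may erode through proton loss or a 1,2-hydride shift in the C4 cation. The 2'-oxygen may also participate with loss of its MOM group, or the prenyl alkene may be protonated. The fallback replaces the cation by a radical. It sets out from 20. NaH, CS2 and MeI give the S-methyl xanthate F6, and Bu3SnH with AIBN in toluene at 80 °C (Barton–McCombie deoxygenation) returns to 21. The C4 radical has no pathway that touches C3.

3. Step 10. Hydride transfer to the electron-rich, peri-substituted ketone may be slow, which gives reversible ring opening to 18 and its reduction time to interfere. The facial match may also be poor. The fallback sets C3 by enantioselective protonation and C4 by substrate control. It sets out from 19. KN(SiMe3)2 and allyl chloroformate give the allyl enol carbonate F4. Pd2(dba)3 with t-Bu-PHOX (the ligand antipode that leads to the R ketone) and formic acid effect decarboxylative asymmetric protonation to the (R)-isoflavanone F5. LiBH(s-Bu)3 in THF at −78 °C, attacking anti to the C3 aryl group, returns to 20.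

Further compounds
F1 | step 9 | 2-[4-methoxy-2-(methoxymethoxy)-3-(3-methylbut-2-enyl)phenyl]ethanol | OCCc1ccc(OC)c(CC=C(C)C)c1OCOC
F2 | step 9 | 2-[4-methoxy-2-(methoxymethoxy)-3-(3-methylbut-2-enyl)phenyl]acetic acid | OC(=O)Cc1ccc(OC)c(CC=C(C)C)c1OCOC
F3 | step 9 | 1-[2-hydroxy-6-methoxy-4-(methoxymethoxy)phenyl]-2-[4-methoxy-2-(methoxymethoxy)-3-(3-methylbut-2-enyl)phenyl]ethanone | COCOc1cc(O)c(C(=O)Cc2ccc(OC)c(CC=C(C)C)c2OCOC)c(OC)c1
F4 | step 10 | allyl 5-methoxy-7-(methoxymethoxy)-3-[4-methoxy-2-(methoxymethoxy)-3-(3-methylbut-2-enyl)phenyl]-2H-chromen-4-yl carbonate | COc1cc(OCOC)cc2c1C(OC(=O)OCC=C)=C(c1ccc(OC)c(CC=C(C)C)c1OCOC)CO2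
F5 | step 10 | (3R)-5-methoxy-7-(methoxymethoxy)-3-[4-methoxy-2-(methoxymethoxy)-3-(3-methylbut-2-enyl)phenyl]chroman-4-one | COc1cc(OCOC)cc2c1C(=O)[C@H](c1ccc(OC)c(CC=C(C)C)c1OCOC)CO2
F6 | step 11 | O-[(3R,4R)-5-methoxy-7-(methoxymethoxy)-3-[4-methoxy-2-(methoxymethoxy)-3-(3-methylbut-2-enyl)phenyl]chroman-4-yl] S-methyl dithiocarbonate | COc1cc(OCOC)cc2c1[C@H](OC(=S)SC)[C@H](c1ccc(OC)c(CC=C(C)C)c1OCOC)CO2
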